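Retrosynthesis: the C8–O acyl bond is cut first (esterification with inversion by the oxirane acid), then C7–C8, the last bond of the ten-membered carbocycle, then C7=C11 of the butenolide (ring-closing metathesis) with its C6–O acyl bond, then C3–C4 (alkenyl iodide + aldehyde) and C1–C2 (alkenylalanate + ethylene oxide).
Enabling feature: in the α-methylene-γ-lactone the atoms C13–C11–C7 form an allyl unit whose γ-carbon C7 carries the C8 carbinol, so the ring C1–C10 can be closed by adding a 3-(metallomethyl)butenolide to a C8 aldehyde; the same event sets C7 and C8 and lays down the exocyclic methylene.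
Forward order of rings: side-chain oxirane, C1–C10 oxirane, butenolide, then the ten-membered ring last; only an esterification follows.
Stereochemistry: C2′/C3′ by Sharpless epoxidation, C1/C10 by Shi epoxidation, C6 by Sharpless kinetic resolution, C3 by CBS reduction, C7/C8 in the ring closure (trans-lactone, 8α-OH), C8 inverted when the epoxy ester is attached.

Key step: step 21

Remark: positions are given in germacrane numbering (C1–C15; C2′/C3′ in the oxirane acid); PMB = 4-methoxybenzyl, TES = triethylsilyl; the ring closure is expected to give the 8α-alcohol, and step 22 is planned on that basis.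

Step 1
Reactants: 1 angelic acid, (2Z)-2-methylbut-2-enoic acid
Product: 2 (2Z)-2-methylbut-2-en-1-ol
Conditions: LiAlH4, Et2O, 0 °C; aq. NaOH
Reagents that add atoms: none
Why: Hydride reduction of the carboxylic acid with LiAlH4 at 0 °C should leave the trisubstituted Z-olefin untouched and unisomerised.

Step 2
Reactants: 2 (2Z)-2-methylbut-2-en-1-ol
Product: 3 [(2S,3R)-2,3-dimethyloxiran-2-yl]methanol
Conditions: Ti(OiPr)4 (cat.), L-(+)-diethyl tartrate (cat.), t-BuOOH, 4 Å MS, CH2Cl2, −20 °C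
Reagents that add atoms: tert-butyl hydroperoxide, CC(C)(C)OO
Why: Sharpless asymmetric epoxidation, in which the L-(+)-tartrate catalyst delivers oxygen to the olefin face that gives C2 S and C3 R, while the Z-olefin fixes the hydroxymethyl group and the C3 methyl cis.

Step 3
Reactants: 3 [(2S,3R)-2,3-dimethyloxiran-2-yl]methanol
Product: 4 (2R,3R)-2,3-dimethyloxirane-2-carboxylic acid
Conditions: RuCl3·xH2O (cat.), NaIO4, MeCN/EtOAc/H2O, 0 °C → rt
Reagents that add atoms: sodium periodate, [Na+].[O-]I(=O)(=O)=O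
Why: RuO4-catalysed oxidation of the primary alcohol is the usual passage from 2,3-epoxy alcohols to glycidic acids and leaves both stereocentres untouched (C2 changes from S to R by priority only).

Step 4
Reactants: 5 but-3-yn-1-ol
Product: 6 1-[(but-3-yn-1-yloxy)methyl]-4-methoxybenzene
Conditions: NaH, 4-methoxybenzyl chloride, Bu4NI (cat.), THF, 0 °C → rt
Reagents that add atoms: 4-methoxybenzyl chloride, COc1ccc(CCl)cc1
Why: Williamson ether synthesis protects the future C8 oxygen with a group that can later be removed oxidatively in the presence of esters, oxirane and an allylic bromide.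

Step 5
Reactants: 6 1-[(but-3-yn-1-yloxy)methyl]-4-methoxybenzene
Product: 9 (3E)-6-(PMB-oxy)-4-methylhex-3-en-1-ol, via alkenylalane 7 (not isolated), via lithium alkenylalanate 8 (not isolated)
Conditions: Me3Al, Cp2ZrCl2 (cat.), CH2Cl2, 0 °C → rt; evaporation; n-BuLi, hexane/THF, −78 °C; ethylene oxide, −78 → 0 °C
Reagents that add atoms: trimethylaluminium, C[Al](C)C; ethylene oxide, C1CO1
Why: Zr-catalysed Negishi carboalumination adds Me–Al syn with methyl on the internal carbon and so fixes the E-trisubstituted C1=C10 olefin, and the alanate formed with n-BuLi is nucleophilic enough to open ethylene oxide at carbon.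

Step 6
Reactants: 9 (3E)-6-(PMB-oxy)-4-methylhex-3-en-1-ol
Product: 10 2-{(2R,3R)-3-[2-(PMB-oxy)ethyl]-3-methyloxiran-2-yl}ethan-1-ol
Conditions: D-fructose-derived Shi ketone (1,2:4,5-di-O-isopropylidene-β-D-erythro-2,3-hexodiulo-2,6-pyranose, cat.), Oxone (2KHSO5·KHSO4·K2SO4), K2CO3, Bu4NHSO4, MeCN/dimethoxymethane/aq. Na2B4O7–Na2EDTA, 0 °C
Reagents that add atoms: potassium peroxymonosulfate, [K+].[O-]S(=O)(=O)OO
Why: Shi asymmetric epoxidation, in which the dioxirane of the D-fructose ketone attacks E-trisubstituted olefins through the spiro transition state from the face that gives the (R,R)-oxirane, here C1 and C10.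

Step 7
Reactants: 10 2-{(2R,3R)-3-[2-(PMB-oxy)ethyl]-3-methyloxiran-2-yl}ethan-1-ol
Product: 11 2-{(2R,3R)-3-[2-(PMB-oxy)ethyl]-3-methyloxiran-2-yl}acetaldehyde
Conditions: Dess–Martin periodinane, NaHCO3, CH2Cl2, 0 °C; used at once
Reagents that add atoms: none
Why: Dess–Martin oxidation under buffered, non-basic conditions should give the β,γ-epoxy aldehyde without β-elimination of the oxirane.

Step 8
Reactants: 12 acrolein (prop-2-enal); 13 prop-1-yn-1-ylmagnesium bromide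
Product: 14 rac-hex-1-en-4-yn-3-ol
Conditions: THF, −78 → 0 °C; aq. NH4Cl
Reagents that add atoms: none
Why: 1,2-Addition of the alkynyl Grignard reagent to the enal gives the vinyl propynyl carbinol that holds C4–C7 and C15.

Step 9
Reactants: 14 rac-hex-1-en-4-yn-3-ol
Product: 16 rac-(4Z)-5-iodohexa-1,4-dien-3-ol, via cyclic sodium alkenylalanate 15 (not isolated)
Conditions: NaAlH2(OCH2CH2OMe)2 (Red-Al), THF, 0 °C → rt; EtOAc; then I2, −78 → 0 °C
Reagents that add atoms: iodine, II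
Why: Hydroxyl-directed trans-hydroalumination of the propargylic alcohol puts hydride on the proximal and aluminium on the distal alkyne carbon, and iodinolysis with retention gives the Z-alkenyl iodide with iodine cis to the carbinol carbon.

Step 10
Reactants: 16 rac-(4Z)-5-iodohexa-1,4-dien-3-ol
Product: 17 (3S,4Z)-5-iodohexa-1,4-dien-3-ol
Conditions: Ti(OiPr)4 (cat.), L-(+)-diisopropyl tartrate (cat.), t-BuOOH (0.6 equiv), 4 Å MS, CH2Cl2, −20 °C; stopped just past half conversion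
Reagents that add atoms: none
Why: Sharpless kinetic resolution, in which the L-(+)-tartrate catalyst epoxidises the vinyl group of the (R)-alcohol quickly and leaves the (S)-alcohol (the Z-iodoalkene arm is inert), which sets C6.

Step 11
Reactants: 17 (3S,4Z)-5-iodohexa-1,4-dien-3-ol
Product: 18 triethyl{[(3S,4Z)-5-iodohexa-1,4-dien-3-yl]oxy}silane
Conditions: Et3SiCl, imidazole, CH2Cl2, 0 °C
Reagents that add atoms: chlorotriethylsilane, CC[Si](Cl)(CC)CC
Why: Silylation masks the C6 hydroxyl so that it can be told apart from the C3 hydroxyl made in the next step.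

Step 12
Reactants: 18 triethyl{[(3S,4Z)-5-iodohexa-1,4-dien-3-yl]oxy}silane; 11 2-{(2R,3R)-3-[2-(PMB-oxy)ethyl]-3-methyloxiran-2-yl}acetaldehyde
Product: 20 (3Z,5S)-1-{(2R,3R)-3-[2-(PMB-oxy)ethyl]-3-methyloxiran-2-yl}-3-methyl-5-(TES-oxy)hepta-3,6-dien-2-ol (both epimers at the carbinol carbon; this is C3), via alkenylchromium dichloride 19 (not isolated)
Conditions: CrCl2 (excess), NiCl2 (cat.), DMSO, rt
Reagents that add atoms: none
Why: Ni-catalysed, Cr-mediated Nozaki–Hiyama–Kishi coupling forms C3–C4 with retention of the Z-olefin under non-basic conditions that the oxirane and the enolisable aldehyde tolerate; C3 is formed without control and is corrected in steps 13 and 14.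

Step 13
Reactants: 20 (3Z,5S)-1-{(2R,3R)-3-[2-(PMB-oxy)ethyl]-3-methyloxiran-2-yl}-3-methyl-5-(TES-oxy)hepta-3,6-dien-2-ol
Product: 21 (3Z,5S)-1-{(2R,3R)-3-[2-(PMB-oxy)ethyl]-3-methyloxiran-2-yl}-3-methyl-5-(TES-oxy)hepta-3,6-dien-2-one
Conditions: Dess–Martin periodinane, NaHCO3, CH2Cl2, 0 °C
Reagents that add atoms: none
Why: Dess–Martin oxidation converges both C3 epimers on one Z-enone under buffered conditions that should not isomerise the olefin or open the oxirane.

Step 14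
Reactants: 21 (3Z,5S)-1-{(2R,3R)-3-[2-(PMB-oxy)ethyl]-3-methyloxiran-2-yl}-3-methyl-5-(TES-oxy)hepta-3,6-dien-2-one
Product: 22 (2S,3Z,5S)-1-{(2R,3R)-3-[2-(PMB-oxy)ethyl]-3-methyloxiran-2-yl}-3-methyl-5-(TES-oxy)hepta-3,6-dien-2-ol
Conditions: (R)-2-methyl-CBS-oxazaborolidine, catecholborane, toluene, −78 °C
Reagents that add atoms: none
Why: Corey–Bakshi–Shibata reduction, in which the α-methylalkenyl group is the large and the CH2 group the small ketone substituent, so the (R)-catalyst should give the 3S alcohol, and catecholborane at −78 °C avoids hydroboration of the vinyl group and 1,4-reduction.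

Step 15
Reactants: 22 (2S,3Z,5S)-1-{(2R,3R)-3-[2-(PMB-oxy)ethyl]-3-methyloxiran-2-yl}-3-methyl-5-(TES-oxy)hepta-3,6-dien-2-ol
Product: 23 (2S,3Z,5S)-1-{(2R,3R)-3-[2-(PMB-oxy)ethyl]-3-methyloxiran-2-yl}-3-methyl-5-(TES-oxy)hepta-3,6-dien-2-yl 3-methylbutanoate
Conditions: 3-methylbutanoyl chloride, pyridine, DMAP (cat.), CH2Cl2, 0 °C
Reagents that add atoms: 3-methylbutanoyl chloride, CC(C)CC(=O)Cl
Why: Acylation of the only free hydroxyl installs the C3 isovalerate with retention.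

Step 16
Reactants: 23 (2S,3Z,5S)-1-{(2R,3R)-3-[2-(PMB-oxy)ethyl]-3-methyloxiran-2-yl}-3-methyl-5-(TES-oxy)hepta-3,6-dien-2-yl 3-methylbutanoate
Product: 24 (2S,3Z,5S)-5-hydroxy-1-{(2R,3R)-3-[2-(PMB-oxy)ethyl]-3-methyloxiran-2-yl}-3-methylhepta-3,6-dien-2-yl 3-methylbutanoate
Conditions: HF·pyridine, excess pyridine, THF, 0 °C
Reagents that add atoms: none
Why: Buffered fluoride-mediated desilylation frees the C6 hydroxyl without opening the trisubstituted oxirane or moving the ester.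

Step 17
Reactants: 24 (2S,3Z,5S)-5-hydroxy-1-{(2R,3R)-3-[2-(PMB-oxy)ethyl]-3-methyloxiran-2-yl}-3-methylhepta-3,6-dien-2-yl 3-methylbutanoate; 25 2-(bromomethyl)prop-2-enoic acid
Product: 26 (3S,4Z,6S)-7-{(2R,3R)-3-[2-(PMB-oxy)ethyl]-3-methyloxiran-2-yl}-5-methyl-6-[(3-methylbutanoyl)oxy]hepta-1,4-dien-3-yl 2-(bromomethyl)prop-2-enoate
Conditions: DCC, DMAP (cat.), CH2Cl2, −20 → 0 °C
Reagents that add atoms: none
Why: Steglich esterification at low temperature with little DMAP attaches C11–C13 to the C6 oxygen before the allylic bromide can be displaced.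

Step 18
Reactants: 26 (3S,4Z,6S)-7-{(2R,3R)-3-[2-(PMB-oxy)ethyl]-3-methyloxiran-2-yl}-5-methyl-6-[(3-methylbutanoyl)oxy]hepta-1,4-dien-3-yl 2-(bromomethyl)prop-2-enoate
Product: 27 (2S,3Z)-4-[(2R)-4-(bromomethyl)-5-oxo-2,5-dihydrofuran-2-yl]-1-{(2R,3R)-3-[2-(PMB-oxy)ethyl]-3-methyloxiran-2-yl}-3-methylbut-3-en-2-yl 3-methylbutanoate
Conditions: second-generation Grubbs catalyst RuCl2(=CHPh)(H2IMes)(PCy3) (cat.), CH2Cl2 (dilute), 40 °C
Reagents that add atoms: none
Why: Ring-closing metathesis, in which the ruthenium alkylidene forms at the vinyl group and closes on the 1,1-disubstituted acrylate to give the butenolide, while the trisubstituted C4=C5 olefin is too hindered to take part.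

Step 19
Reactants: 27 (2S,3Z)-4-[(2R)-4-(bromomethyl)-5-oxo-2,5-dihydrofuran-2-yl]-1-{(2R,3R)-3-[2-(PMB-oxy)ethyl]-3-methyloxiran-2-yl}-3-methylbut-3-en-2-yl 3-methylbutanoate
Product: 28 (2S,3Z)-4-[(2R)-4-(bromomethyl)-5-oxo-2,5-dihydrofuran-2-yl]-1-[(2R,3R)-3-(2-hydroxyethyl)-3-methyloxiran-2-yl]-3-methylbut-3-en-2-yl 3-methylbutanoate
Conditions: DDQ, CH2Cl2/pH 7 phosphate buffer, 0 °C
Reagents that add atoms: none
Why: Oxidative cleavage of the PMB ether with DDQ is neutral and non-nucleophilic, so the allylic bromide, esters and oxirane should survive.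

Step 20
Reactants: 28 (2S,3Z)-4-[(2R)-4-(bromomethyl)-5-oxo-2,5-dihydrofuran-2-yl]-1-[(2R,3R)-3-(2-hydroxyethyl)-3-methyloxiran-2-yl]-3-methylbut-3-en-2-yl 3-methylbutanoate
Product: 29 (2S,3Z)-4-[(2R)-4-(bromomethyl)-5-oxo-2,5-dihydrofuran-2-yl]-1-[(2R,3R)-3-methyl-3-(2-oxoethyl)oxiran-2-yl]-3-methylbut-3-en-2-yl 3-methylbutanoate
Conditions: Dess–Martin periodinane, NaHCO3, CH2Cl2, 0 °C; used crude
Reagents that add atoms: none
Why: Buffered Dess–Martin oxidation gives the C8 aldehyde without base, which the β,γ-epoxy aldehyde and the allylic bromide would not tolerate.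

Step 21
Reactants: 29 (2S,3Z)-4-[(2R)-4-(bromomethyl)-5-oxo-2,5-dihydrofuran-2-yl]-1-[(2R,3R)-3-methyl-3-(2-oxoethyl)oxiran-2-yl]-3-methylbut-3-en-2-yl 3-methylbutanoate
Product: 31 (1R,3S,4Z,6R,7R,8S,10R)-1,10-epoxy-8-hydroxy-3-[(3-methylbutanoyl)oxy]germacra-4,11(13)-dien-12,6-olide, via allylchromium dichloride 30 (not isolated)
Conditions: CrCl2 (excess), DMF, rt, slow addition of 29 by syringe pump to about 2 mM; aq. NH4Cl
Reagents that add atoms: none
Why: CrCl2 (divalent chromium, two single-electron transfers) converts the allylic bromide of 29 into the allylchromium dichloride 30, whose γ-carbon is C7 of the butenolide, and this adds to the C8 aldehyde through a six-membered chair transition state (Cr–C13–C11–C7···C8–O), so that C7–C8 forms, the double bond moves to C11=C13 and the α-methylene-γ-lactone appears in the same event. The closest known reaction types are the Cr-mediated intramolecular Nozaki–Hiyama–Kishi allylation of aldehydes by 2-(bromomethyl)alk-2-enoates, which closes ten-membered germacrane rings, and the Barbier allylation of aldehydes by 3-(bromomethyl)furan-2(5H)-ones. The ten-membered carbocycle closes in the 10-exo-trig mode by γ-attack (SE2′) on the carbonyl carbon; α-attack through C13 would need a twelve-membered ring without a cyclic transition state and is not expected. C7 is set by attack on the lactone face anti to the C5 substituent at C6 (6R), which gives the trans-fused lactone (7R) that a ten-membered ring takes up without eclipsing C5 and C8, and C8 is set by the chair transition state, in which the lactone ring locks C6 trans to the CH2Cr group and the tether carbon C9 lies pseudo-equatorial and anti to C11, giving the anti adduct (8S, 8α-OH). The step needs ring closure to beat oligomerisation and to leave esters, lactone and oxirane alone, which high dilution, the chain-folding Z-C4=C5 olefin and trans-oxirane, and the aldehyde selectivity of allylchromium reagents should secure. The 8S configuration is the one wanted, because step 22 attaches the ester with inversion.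

Step 22
Reactants: 31 (1R,3S,4Z,6R,7R,8S,10R)-1,10-epoxy-8-hydroxy-3-[(3-methylbutanoyl)oxy]germacra-4,11(13)-dien-12,6-olide; 4 (2R,3R)-2,3-dimethyloxirane-2-carboxylic acid
Product: 32 (1R,3S,4Z,6R,7R,8R,10R)-8-{[(2R,3R)-2,3-dimethyloxiran-2-yl]carbonyloxy}-1,10-epoxy-3-[(3-methylbutanoyl)oxy]germacra-4,11(13)-dien-12,6-olide (CNP0167461.2)
Conditions: PPh3, diisopropyl azodicarboxylate, toluene, 0 °C → rt; 31 added last to the preformed betaine
Reagents that add atoms: none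
Why: Mitsunobu esterification, in which the carboxylate of 4 displaces the C8 oxyphosphonium group in an SN2 reaction with inversion (8S → 8R); the glycidic acid is acidic enough to protonate the betaine, and preforming the betaine limits contact of free PPh3 with the α-methylene lactone.

Compound list
1 | angelic acid, (2Z)-2-methylbut-2-enoic acid | C/C=C(/C)C(=O)O | starting material
2 | (2Z)-2-methylbut-2-en-1-ol | C/C=C(/C)CO | intermediate
3 | [(2S,3R)-2,3-dimethyloxiran-2-yl]methanol | OC[C@]1(C)O[C@@H]1C | intermediate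
4 | (2R,3R)-2,3-dimethyloxirane-2-carboxylic acid | OC(=O)[C@]1(C)O[C@@H]1C | intermediate
5 | but-3-yn-1-ol | C#CCCO | starting material
6 | 1-[(but-3-yn-1-yloxy)methyl]-4-methoxybenzene | C#CCCOCc1ccc(OC)cc1 | intermediate
7 | [(1E)-4-(PMB-oxy)-2-methylbut-1-en-1-yl]dimethylalane | C[Al](C)/C=C(\C)CCOCc1ccc(OC)cc1 | intermediate
8 | lithium butyl[(1E)-4-(PMB-oxy)-2-methylbut-1-en-1-yl]dimethylalanate | [Li+].CCCC[Al-](C)(C)/C=C(\C)CCOCc1ccc(OC)cc1 | intermediate
9 | (3E)-6-(PMB-oxy)-4-methylhex-3-en-1-ol | OCC/C=C(\C)CCOCc1ccc(OC)cc1 | intermediate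
10 | 2-{(2R,3R)-3-[2-(PMB-oxy)ethyl]-3-methyloxiran-2-yl}ethan-1-ol | OCC[C@H]1O[C@]1(C)CCOCc2ccc(OC)cc2 | intermediate
11 | 2-{(2R,3R)-3-[2-(PMB-oxy)ethyl]-3-methyloxiran-2-yl}acetaldehyde | O=CC[C@H]1O[C@]1(C)CCOCc2ccc(OC)cc2 | intermediate
12 | acrolein (prop-2-enal) | C=CC=O | starting material
13 | prop-1-yn-1-ylmagnesium bromide | CC#C[Mg]Br | starting material
14 | rac-hex-1-en-4-yn-3-ol | C=CC(O)C#CC | intermediate
15 | sodium 2,2-bis(2-methoxyethoxy)-3-methyl-5-vinyl-2,5-dihydro-1,2-oxaluminol-2-uide (cyclic alkenylalanate) | [Na+].C=CC1O[Al-](OCCOC)(OCCOC)C(C)=C1 | intermediate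
16 | rac-(4Z)-5-iodohexa-1,4-dien-3-ol | C=CC(O)/C=C(/C)I | intermediate
17 | (3S,4Z)-5-iodohexa-1,4-dien-3-ol | C=C[C@H](O)/C=C(/C)I | intermediate
18 | triethyl{[(3S,4Z)-5-iodohexa-1,4-dien-3-yl]oxy}silane | C=C[C@H](O[Si](CC)(CC)CC)/C=C(/C)I | intermediate
19 | dichloro[(2Z,4S)-4-(TES-oxy)hexa-2,5-dien-2-yl]chromium (trivalent chromium) | C=C[C@H](O[Si](CC)(CC)CC)/C=C(/C)[Cr](Cl)Cl | intermediate
20 | (3Z,5S)-1-{(2R,3R)-3-[2-(PMB-oxy)ethyl]-3-methyloxiran-2-yl}-3-methyl-5-(TES-oxy)hepta-3,6-dien-2-ol, both C2 epimers (C2 is C3 of the germacrane) | C=C[C@H](O[Si](CC)(CC)CC)/C=C(/C)C(O)C[C@H]1O[C@]1(C)CCOCc2ccc(OC)cc2 | intermediate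
21 | (3Z,5S)-1-{(2R,3R)-3-[2-(PMB-oxy)ethyl]-3-methyloxiran-2-yl}-3-methyl-5-(TES-oxy)hepta-3,6-dien-2-one | C=C[C@H](O[Si](CC)(CC)CC)/C=C(/C)C(=O)C[C@H]1O[C@]1(C)CCOCc2ccc(OC)cc2 | intermediate
22 | (2S,3Z,5S)-1-{(2R,3R)-3-[2-(PMB-oxy)ethyl]-3-methyloxiran-2-yl}-3-methyl-5-(TES-oxy)hepta-3,6-dien-2-ol | C=C[C@H](O[Si](CC)(CC)CC)/C=C(/C)[C@@H](O)C[C@H]1O[C@]1(C)CCOCc2ccc(OC)cc2 | intermediate
23 | (2S,3Z,5S)-1-{(2R,3R)-3-[2-(PMB-oxy)ethyl]-3-methyloxiran-2-yl}-3-methyl-5-(TES-oxy)hepta-3,6-dien-2-yl 3-methylbutanoate | C=C[C@H](O[Si](CC)(CC)CC)/C=C(/C)[C@@H](OC(=O)CC(C)C)C[C@H]1O[C@]1(C)CCOCc2ccc(OC)cc2 | intermediate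
24 | (2S,3Z,5S)-5-hydroxy-1-{(2R,3R)-3-[2-(PMB-oxy)ethyl]-3-methyloxiran-2-yl}-3-methylhepta-3,6-dien-2-yl 3-methylbutanoate | C=C[C@H](O)/C=C(/C)[C@@H](OC(=O)CC(C)C)C[C@H]1O[C@]1(C)CCOCc2ccc(OC)cc2 | intermediate
25 | 2-(bromomethyl)prop-2-enoic acid | C=C(CBr)C(=O)O | starting material
26 | (3S,4Z,6S)-7-{(2R,3R)-3-[2-(PMB-oxy)ethyl]-3-methyloxiran-2-yl}-5-methyl-6-[(3-methylbutanoyl)oxy]hepta-1,4-dien-3-yl 2-(bromomethyl)prop-2-enoate | C=C[C@H](OC(=O)C(=C)CBr)/C=C(/C)[C@@H](OC(=O)CC(C)C)C[C@H]1O[C@]1(C)CCOCc2ccc(OC)cc2 | intermediate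
27 | (2S,3Z)-4-[(2R)-4-(bromomethyl)-5-oxo-2,5-dihydrofuran-2-yl]-1-{(2R,3R)-3-[2-(PMB-oxy)ethyl]-3-methyloxiran-2-yl}-3-methylbut-3-en-2-yl 3-methylbutanoate | BrCC1=C[C@H](OC1=O)/C=C(/C)[C@@H](OC(=O)CC(C)C)C[C@H]2O[C@]2(C)CCOCc3ccc(OC)cc3 | intermediate
28 | (2S,3Z)-4-[(2R)-4-(bromomethyl)-5-oxo-2,5-dihydrofuran-2-yl]-1-[(2R,3R)-3-(2-hydroxyethyl)-3-methyloxiran-2-yl]-3-methylbut-3-en-2-yl 3-methylbutanoate | BrCC1=C[C@H](OC1=O)/C=C(/C)[C@@H](OC(=O)CC(C)C)C[C@H]2O[C@]2(C)CCO | intermediate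
29 | (2S,3Z)-4-[(2R)-4-(bromomethyl)-5-oxo-2,5-dihydrofuran-2-yl]-1-[(2R,3R)-3-methyl-3-(2-oxoethyl)oxiran-2-yl]-3-methylbut-3-en-2-yl 3-methylbutanoate | BrCC1=C[C@H](OC1=O)/C=C(/C)[C@@H](OC(=O)CC(C)C)C[C@H]2O[C@]2(C)CC=O | intermediate
30 | allylchromium dichloride of 29 (CrCl2 group in place of Br at C13; trivalent chromium) | Cl[Cr](Cl)CC1=C[C@H](OC1=O)/C=C(/C)[C@@H](OC(=O)CC(C)C)C[C@H]2O[C@]2(C)CC=O | intermediate
31 | (1R,3S,4Z,6R,7R,8S,10R)-1,10-epoxy-8-hydroxy-3-[(3-methylbutanoyl)oxy]germacra-4,11(13)-dien-12,6-olide | C=C1C(=O)O[C@@H]2/C=C(/C)[C@@H](OC(=O)CC(C)C)C[C@H]3O[C@]3(C)C[C@H](O)[C@@H]12 | intermediate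
32 | (1R,3S,4Z,6R,7R,8R,10R)-8-{[(2R,3R)-2,3-dimethyloxiran-2-yl]carbonyloxy}-1,10-epoxy-3-[(3-methylbutanoyl)oxy]germacra-4,11(13)-dien-12,6-olide (CNP0167461.2) | C=C1C(=O)O[C@@H]2/C=C(/C)[C@@H](OC(=O)CC(C)C)C[C@H]3O[C@]3(C)C[C@@H](OC(=O)[C@]3(C)O[C@@H]3C)[C@@H]12 | target

Total step count: 22.
Longest linear sequence: 15 steps (steps 8–11, then 12–22; the branch through steps 4–7 and 12–22 is equally long).

Steps most likely to fail

1. Step 21. Intermolecular allylation (oligomerisation) may outrun ring closure, the aldehyde may add to the lactone face syn to C5 or with the tether pseudo-axial so that other C7/C8 diastereomers form, or the chromium salts may open the β,γ-epoxy aldehyde before it cyclises. The fallback sets C7 and C8 in a known intermolecular Barbier reaction and closes the same ring at C3–C4 by a Nozaki–Hiyama–Kishi macrocyclisation. It sets out from 17 and 10 and comes back at 32.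
   - Alcohol 17 is esterified with 25 (DCC) to (3S,4Z)-5-iodohexa-1,4-dien-3-yl 2-(bromomethyl)prop-2-enoate F1, and ring-closing metathesis gives (5S)-3-(bromomethyl)-5-[(1Z)-2-iodoprop-1-en-1-yl]furan-2(5H)-one F2.
   - Alcohol 10 is silylated (t-BuMe2SiCl, imidazole) to tert-butyl(2-{(2R,3R)-3-[2-(PMB-oxy)ethyl]-3-methyloxiran-2-yl}ethoxy)dimethylsilane F3. DDQ then gives 2-[(2R,3R)-3-(2-{[tert-butyl(dimethyl)silyl]oxy}ethyl)-2-methyloxiran-2-yl]ethan-1-ol F4, and Dess–Martin oxidation gives 2-[(2R,3R)-3-(2-{[tert-butyl(dimethyl)silyl]oxy}ethyl)-2-methyloxiran-2-yl]acetaldehyde F5.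
   - Zinc in THF/aq. NH4Cl converts F2 into the allylzinc bromide of F2 F6, which should add to F5 anti to the C6 substituent and through the chair transition state. The product is the seco-lactone (4R,5S)-4-{(1S)-2-[(2R,3R)-3-(2-{[tert-butyl(dimethyl)silyl]oxy}ethyl)-2-methyloxiran-2-yl]-1-hydroxyethyl}-5-[(1Z)-2-iodoprop-1-en-1-yl]-3-methylideneoxolan-2-one F7.
   - Mitsunobu esterification of F7 with 4 inverts C8 on this open-chain alcohol and gives the (2R,3R)-2,3-dimethyloxirane-2-carboxylate of the inverted (1R) carbinol F8.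
   - HF·pyridine gives the primary C3 alcohol of F8 F9 and Dess–Martin oxidation gives the C3 aldehyde of F9 F10.
   - CrCl2/NiCl2 in DMSO/THF at high dilution forms the alkenylchromium dichloride of F10 F11, which closes the ring to (1R,4Z,6R,7R,8R,10R)-8-{[(2R,3R)-2,3-dimethyloxiran-2-yl]carbonyloxy}-1,10-epoxy-3-hydroxygermacra-4,11(13)-dien-12,6-olide F12.
   - The 3S epimer of F12 is acylated with 3-methylbutanoyl chloride; the 3R epimer is esterified with 3-methylbutanoic acid under Mitsunobu conditions. Both give 32.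

2. Step 22. The activated C8 oxyphosphonium group may be lost by elimination toward C7 or C9 instead of being displaced at this hindered ring carbon, or PPh3 may add to the α-methylene lactone. The fallback inverts C8 by oxidation and reduction and then esterifies with retention. It sets out from 31 and comes back at 32.
   - Buffered Dess–Martin oxidation gives (1R,3S,4Z,6R,7S,10R)-1,10-epoxy-3-[(3-methylbutanoyl)oxy]-8-oxogermacra-4,11(13)-dien-12,6-olide F13.
   - Reduction at −78 °C with (S)-2-methyl-CBS-oxazaborolidine and catecholborane (branched C7 as the large group), or with NaBH4/CeCl3·7H2O, should give (1R,3S,4Z,6R,7R,8R,10R)-1,10-epoxy-8-hydroxy-3-[(3-methylbutanoyl)oxy]germacra-4,11(13)-dien-12,6-olide F14.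
   - Yamaguchi esterification of F14 with 4 (2,4,6-trichlorobenzoyl chloride, Et3N, DMAP) gives 32.

3. Step 12. The β,γ-epoxy aldehyde 11 may open by β-elimination (E1cB to the γ-hydroxy enal) on the Lewis acidic chromium salts before the C–C bond forms. The fallback replaces the aldehyde by a Weinreb amide and makes the enone directly. It sets out from 10 and 18 and comes back at 21.
   - Alcohol 10 is oxidised (TEMPO, PhI(OAc)2, MeCN/H2O) to 2-{(2R,3R)-3-[2-(PMB-oxy)ethyl]-3-methyloxiran-2-yl}acetic acid F15.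
   - Coupling with MeNHOMe·HCl (EDCI, N-methylmorpholine) gives N-methoxy-N-methyl-2-{(2R,3R)-3-[2-(PMB-oxy)ethyl]-3-methyloxiran-2-yl}acetamide F16.
   - Iodine–magnesium exchange on 18 (iPrMgCl·LiCl, THF, −20 °C) gives chloro[(2Z,4S)-4-(TES-oxy)hexa-2,5-dien-2-yl]magnesium F17, which adds to F16 to give enone 21.

Further compounds
F1 | step 21 | (3S,4Z)-5-iodohexa-1,4-dien-3-yl 2-(bromomethyl)prop-2-enoate | C=C[C@H](OC(=O)C(=C)CBr)/C=C(/C)I
F2 | step 21 | (5S)-3-(bromomethyl)-5-[(1Z)-2-iodoprop-1-en-1-yl]furan-2(5H)-one | BrCC1=C[C@H](OC1=O)/C=C(/C)I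
F3 | step 21 | tert-butyl(2-{(2R,3R)-3-[2-(PMB-oxy)ethyl]-3-methyloxiran-2-yl}ethoxy)dimethylsilane | CC(C)(C)[Si](C)(C)OCC[C@H]1O[C@]1(C)CCOCc2ccc(OC)cc2
F4 | step 21 | 2-[(2R,3R)-3-(2-{[tert-butyl(dimethyl)silyl]oxy}ethyl)-2-methyloxiran-2-yl]ethan-1-ol | CC(C)(C)[Si](C)(C)OCC[C@H]1O[C@]1(C)CCO
F5 | step 21 | 2-[(2R,3R)-3-(2-{[tert-butyl(dimethyl)silyl]oxy}ethyl)-2-methyloxiran-2-yl]acetaldehyde | CC(C)(C)[Si](C)(C)OCC[C@H]1O[C@]1(C)CC=O
F6 | step 21 | allylzinc bromide of F2 (ZnBr in place of Br) | Br[Zn]CC1=C[C@H](OC1=O)/C=C(/C)I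
F7 | step 21 | (4R,5S)-4-{(1S)-2-[(2R,3R)-3-(2-{[tert-butyl(dimethyl)silyl]oxy}ethyl)-2-methyloxiran-2-yl]-1-hydroxyethyl}-5-[(1Z)-2-iodoprop-1-en-1-yl]-3-methylideneoxolan-2-one | C=C1C(=O)O[C@H](/C=C(/C)I)[C@H]1[C@@H](O)C[C@@]2(C)O[C@@H]2CCO[Si](C)(C)C(C)(C)C
F8 | step 21 | (2R,3R)-2,3-dimethyloxirane-2-carboxylate of the inverted (1R) carbinol of F7 | C=C1C(=O)O[C@H](/C=C(/C)I)[C@H]1[C@H](OC(=O)[C@]3(C)O[C@@H]3C)C[C@@]2(C)O[C@@H]2CCO[Si](C)(C)C(C)(C)C
F9 | step 21 | primary C3 alcohol of F8 (silyl group removed) | C=C1C(=O)O[C@H](/C=C(/C)I)[C@H]1[C@H](OC(=O)[C@]3(C)O[C@@H]3C)C[C@@]2(C)O[C@@H]2CCO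
F10 | step 21 | C3 aldehyde of F9 | C=C1C(=O)O[C@H](/C=C(/C)I)[C@H]1[C@H](OC(=O)[C@]3(C)O[C@@H]3C)C[C@@]2(C)O[C@@H]2CC=O
F11 | step 21 | alkenylchromium dichloride of F10 (CrCl2 in place of I; trivalent chromium) | C=C1C(=O)O[C@H](/C=C(/C)[Cr](Cl)Cl)[C@H]1[C@H](OC(=O)[C@]3(C)O[C@@H]3C)C[C@@]2(C)O[C@@H]2CC=O
F12 | step 21 | (1R,4Z,6R,7R,8R,10R)-8-{[(2R,3R)-2,3-dimethyloxiran-2-yl]carbonyloxy}-1,10-epoxy-3-hydroxygermacra-4,11(13)-dien-12,6-olide (C3 epimers) | C=C1C(=O)O[C@@H]2/C=C(/C)C(O)C[C@H]3O[C@]3(C)C[C@@H](OC(=O)[C@]4(C)O[C@@H]4C)[C@@H]12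
F13 | step 22 | (1R,3S,4Z,6R,7S,10R)-1,10-epoxy-3-[(3-methylbutanoyl)oxy]-8-oxogermacra-4,11(13)-dien-12,6-olide | C=C1C(=O)O[C@@H]2/C=C(/C)[C@@H](OC(=O)CC(C)C)C[C@H]3O[C@]3(C)CC(=O)[C@@H]12
F14 | step 22 | (1R,3S,4Z,6R,7R,8R,10R)-1,10-epoxy-8-hydroxy-3-[(3-methylbutanoyl)oxy]germacra-4,11(13)-dien-12,6-olide | C=C1C(=O)O[C@@H]2/C=C(/C)[C@@H](OC(=O)CC(C)C)C[C@H]3O[C@]3(C)C[C@@H](O)[C@@H]12
F15 | step 12 | 2-{(2R,3R)-3-[2-(PMB-oxy)ethyl]-3-methyloxiran-2-yl}acetic acid | OC(=O)C[C@H]1O[C@]1(C)CCOCc2ccc(OC)cc2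
F16 | step 12 | N-methoxy-N-methyl-2-{(2R,3R)-3-[2-(PMB-oxy)ethyl]-3-methyloxiran-2-yl}acetamide | CON(C)C(=O)C[C@H]1O[C@]1(C)CCOCc2ccc(OC)cc2
F17 | step 12 | chloro[(2Z,4S)-4-(TES-oxy)hexa-2,5-dien-2-yl]magnesium | C=C[C@H](O[Si](CC)(CC)CC)/C=C(/C)[Mg]Cl
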